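**Strategy.** The cyclobutane of the target is read as isobutylene (ring C-4 H2 and C-3 Me2) laid across the C-1–C-2 bond of an acyclic enoyl unit, the C(=CH2) carbon on C-1 being a masked acyl carbon. One visible-light [2+2] photocycloaddition of a chiral-rhodium-chelated (E)-enoyl pyrazole with isobutylene forms C-1–C-4 and C-2–C-3, closes the four-membered ring and sets both stereocentres (1S,2R, trans). The precursor is the N-enoyl-3,5-dimethylpyrazole whose β-carbon carries the ketal-protected 3-oxobutyl chain, made in three steps. The acyl pyrazole then serves directly as ketone precursor for Grignard addition, methylenation, deprotection and linoleoylation.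

Key step: step 4

Assumption: for a β-alkyl acceptor the sense of induction of the rhodium catalyst is not secure; the Δ complex is written, and the Λ complex is taken instead if a first run delivers (1R,2S)-8.

Remark: in all names ring C-1 carries the acyl-derived carbon, C-2 the four-carbon chain, C-3 the two methyl groups and C-4 is the ring CH2. Fleeting species (excited states, the 1,4-biradical, O-acylisoureas, metallacyclobutanes, oxaphosphetanes) are not numbered.

Step 1
Reactants: 1 hex-5-en-2-one
Product: 2 2-(but-3-en-1-yl)-2-methyl-1,3-dioxolane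
Conditions: ethylene glycol (1.5 equiv), p-TsOH·H2O (1 mol%), cyclohexane, Dean–Stark, reflux; NaHCO3, distillation
Reagents that add atoms: ethylene glycol, OCCO
Why: Acid-catalysed ketalisation, driven to completion by azeotropic removal of water; the terminal alkene is inert and no stereocentre is involved.

Step 2
Reactants: 2 2-(but-3-en-1-yl)-2-methyl-1,3-dioxolane; 3 acrylic acid
Product: 4 (2E)-5-(2-methyl-1,3-dioxolan-2-yl)pent-2-enoic acid
Conditions: 3 (3 equiv), second-generation Hoveyda–Grubbs catalyst RuCl2(SIMes)(=CH-C6H4-2-OiPr) (2.5 mol%), dry CH2Cl2, 40 °C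
Reagents that add atoms: none
Why: Olefin cross metathesis between a terminal alkene that homodimerises reversibly and electron-poor acrylic acid that does not, so that secondary metathesis should funnel the material to the cross product with (E) geometry under thermodynamic control, the ketal being inert in the absence of water.

Step 3
Reactants: 4 (2E)-5-(2-methyl-1,3-dioxolan-2-yl)pent-2-enoic acid; 5 3,5-dimethyl-1H-pyrazole
Product: 6 (2E)-1-(3,5-dimethyl-1H-pyrazol-1-yl)-5-(2-methyl-1,3-dioxolan-2-yl)pent-2-en-1-one
Conditions: DCC (1.1 equiv), DMAP (10 mol%), CH2Cl2, 0 °C → rt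
Reagents that add atoms: none
Why: Steglich-type carbodiimide coupling with DMAP as acyl-transfer catalyst should acylate the pyrazole N–H under neutral conditions that leave the ketal and the (E)-alkene untouched.

Step 4
Reactants: 6 (2E)-1-(3,5-dimethyl-1H-pyrazol-1-yl)-5-(2-methyl-1,3-dioxolan-2-yl)pent-2-en-1-one; 7 isobutylene
Product: 8 (3,5-dimethyl-1H-pyrazol-1-yl){(1S,2R)-3,3-dimethyl-2-[2-(2-methyl-1,3-dioxolan-2-yl)ethyl]cyclobutyl}methanone (trans)
Conditions: Δ-[Rh(C^N)2(MeCN)2]PF6 (C^N = cyclometalated 5-tert-butyl-2-phenylbenzothiazole; 5 mol%), 7 (condensed, 20 equiv), degassed acetone (0.05 M), sealed tube, blue LEDs (420–450 nm), 20 °C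
Reagents that add atoms: none
Why: Proposed new method: 6 should displace the two labile MeCN ligands and chelate the trivalent rhodium centre through the carbonyl oxygen and pyrazole N2, which red-shifts its absorption so that only bound substrate is excited by the LEDs and, after metal-assisted intersystem crossing, reaches a substrate-centred triplet that adds stepwise to free isobutylene. The closest known reaction type is the visible-light [2+2] photocycloaddition of α,β-unsaturated N-acyl azoles bound to chiral Lewis acids with simple alkenes, shown for β-aryl acceptors, together with the classical head-to-tail enone–isobutylene photocycloaddition; a β-alkyl acyclic acceptor and a gaseous unactivated 1,1-dialkylalkene are the untested elements. The cyclobutane closes in two stages, first the C-1–C-4 bond by attack of the electrophilic metal-bound α-carbon radical terminus on the CH2 end of isobutylene to give a triplet 1,4-biradical (secondary radical at C-2, tertiary radical at C-3), then the C-2–C-3 bond by radical recombination after spin inversion. C-1 is set in the first bond formation by the ligand sphere, one tert-butylbenzothiazole wing of the C2-symmetric complex covering one face of the s-cis enoyl unit, and C-2 is set in the closure, where the freely rotating acyclic biradical places the chain trans to the metal-bound acyl group. The step needs head-to-tail regiochemistry, trans diastereoselectivity and one enantioface: the first rests on the polarity match between the Lewis-acid-bound α-acyl radical terminus and the nucleophilic unhindered CH2 of isobutylene, the second on the acyclic chain of 6 that lets the biradical relax (so E/Z scrambling of 6 is harmless), and the third on the bidentate acyl pyrazole of 6, which fixes the s-cis chelate and confines excitation to catalyst-bound substrate.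

Step 5
Reactants: 8 (3,5-dimethyl-1H-pyrazol-1-yl){(1S,2R)-3,3-dimethyl-2-[2-(2-methyl-1,3-dioxolan-2-yl)ethyl]cyclobutyl}methanone; 9 (3-bromopropoxy)(tert-butyl)dimethylsilane
Product: 12 4-[(tert-butyldimethylsilyl)oxy]-1-{(1S,2R)-3,3-dimethyl-2-[2-(2-methyl-1,3-dioxolan-2-yl)ethyl]cyclobutyl}butan-1-one, via Grignard reagent 10 (not isolated), via magnesium hemiaminal 11 (not isolated)
Conditions: 9 (1.4 equiv), Mg turnings (I2-activated), THF, 40 °C; then 8, THF, −78 → 0 °C; sat. aq. NH4Cl
Reagents that add atoms: none
Why: Acyl substitution of an N-acylpyrazole by a Grignard reagent, which like the Weinreb ketone synthesis should stop at the ketone because magnesium is held between the alkoxide oxygen and pyrazole N2 in adduct 11 until work-up; C-1 is not involved and would in any case equilibrate towards trans.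

Step 6
Reactants: 12 4-[(tert-butyldimethylsilyl)oxy]-1-{(1S,2R)-3,3-dimethyl-2-[2-(2-methyl-1,3-dioxolan-2-yl)ethyl]cyclobutyl}butan-1-one
Product: 13 tert-butyl[(4-{(1S,2R)-3,3-dimethyl-2-[2-(2-methyl-1,3-dioxolan-2-yl)ethyl]cyclobutyl}pent-4-en-1-yl)oxy]dimethylsilane
Conditions: Ph3PCH3Br (2.5 equiv), KOtBu (2.3 equiv), THF, 0 °C → rt; then 12, rt → 40 °C
Reagents that add atoms: methyltriphenylphosphonium bromide, C[P+](c1ccccc1)(c1ccccc1)c1ccccc1.[Br-]
Why: Wittig methylenation with the small non-stabilised ylide Ph3P=CH2, which should convert the hindered enolisable ketone into the 1,1-disubstituted alkene without touching ketal or silyl ether.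

Step 7
Reactants: 13 tert-butyl[(4-{(1S,2R)-3,3-dimethyl-2-[2-(2-methyl-1,3-dioxolan-2-yl)ethyl]cyclobutyl}pent-4-en-1-yl)oxy]dimethylsilane
Product: 14 4-[(1S,2R)-3,3-dimethyl-2-(3-oxobutyl)cyclobutyl]pent-4-en-1-ol
Conditions: 1 M aq. HCl/THF (1:5), 0 °C → rt, stopped at full conversion; NaHCO3
Reagents that add atoms: water, O
Why: Acid-catalysed hydrolysis should cleave the dioxolane and the primary silyl ether in one operation, in dilute acid that protonates the 1,1-disubstituted alkene far too slowly to open the path to cyclobutylcarbinyl cation rearrangement.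

Step 8
Reactants: 14 4-[(1S,2R)-3,3-dimethyl-2-(3-oxobutyl)cyclobutyl]pent-4-en-1-ol; 15 linoleic acid
Product: 16 4-[(1S,2R)-3,3-dimethyl-2-(3-oxobutyl)cyclobutyl]pent-4-en-1-yl (9Z,12Z)-octadeca-9,12-dienoate (IN0146)
Conditions: 15 (1.1 equiv), DCC (1.2 equiv), DMAP (10 mol%), CH2Cl2, 0 °C → rt, argon, dark
Reagents that add atoms: none
Why: Steglich esterification of the primary alcohol under neutral conditions at or below room temperature, which should leave the skipped (Z,Z)-diene, the ketone and the exocyclic alkene untouched.

**Compound list**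

1 | hex-5-en-2-one | CC(=O)CCC=C | starting material
2 | 2-(but-3-en-1-yl)-2-methyl-1,3-dioxolane | C=CCCC1(C)OCCO1 | intermediate
3 | acrylic acid | C=CC(=O)O | starting material
4 | (2E)-5-(2-methyl-1,3-dioxolan-2-yl)pent-2-enoic acid | OC(=O)/C=C/CCC1(C)OCCO1 | intermediate
5 | 3,5-dimethyl-1H-pyrazole | Cc1cc(C)[nH]n1 | starting material
6 | (2E)-1-(3,5-dimethyl-1H-pyrazol-1-yl)-5-(2-methyl-1,3-dioxolan-2-yl)pent-2-en-1-one | O=C(/C=C/CCC1(C)OCCO1)n1nc(C)cc1C | intermediate
7 | isobutylene | C=C(C)C | starting material
8 | (3,5-dimethyl-1H-pyrazol-1-yl){(1S,2R)-3,3-dimethyl-2-[2-(2-methyl-1,3-dioxolan-2-yl)ethyl]cyclobutyl}methanone, trans | O=C(n1nc(C)cc1C)[C@H]1CC(C)(C)[C@@H]1CCC2(C)OCCO2 | intermediate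
9 | (3-bromopropoxy)(tert-butyl)dimethylsilane | CC(C)(C)[Si](C)(C)OCCCBr | starting material
10 | {3-[(tert-butyldimethylsilyl)oxy]propyl}magnesium bromide (Grignard reagent, THF solution) | CC(C)(C)[Si](C)(C)OCCC[Mg]Br | intermediate
11 | bromomagnesium 4-[(tert-butyldimethylsilyl)oxy]-1-(3,5-dimethyl-1H-pyrazol-1-yl)-1-{(1S,2R)-3,3-dimethyl-2-[2-(2-methyl-1,3-dioxolan-2-yl)ethyl]cyclobutyl}butan-1-olate (tetrahedral adduct, either configuration at the new carbon) | CC(C)(C)[Si](C)(C)OCCCC(O[Mg]Br)(n1nc(C)cc1C)[C@H]1CC(C)(C)[C@@H]1CCC2(C)OCCO2 | intermediate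
12 | 4-[(tert-butyldimethylsilyl)oxy]-1-{(1S,2R)-3,3-dimethyl-2-[2-(2-methyl-1,3-dioxolan-2-yl)ethyl]cyclobutyl}butan-1-one | CC(C)(C)[Si](C)(C)OCCCC(=O)[C@H]1CC(C)(C)[C@@H]1CCC2(C)OCCO2 | intermediate
13 | tert-butyl[(4-{(1S,2R)-3,3-dimethyl-2-[2-(2-methyl-1,3-dioxolan-2-yl)ethyl]cyclobutyl}pent-4-en-1-yl)oxy]dimethylsilane | C=C(CCCO[Si](C)(C)C(C)(C)C)[C@H]1CC(C)(C)[C@@H]1CCC2(C)OCCO2 | intermediate
14 | 4-[(1S,2R)-3,3-dimethyl-2-(3-oxobutyl)cyclobutyl]pent-4-en-1-ol | C=C(CCCO)[C@H]1CC(C)(C)[C@@H]1CCC(C)=O | intermediate
15 | linoleic acid, (9Z,12Z)-octadeca-9,12-dienoic acid | CCCCC/C=C\C/C=C\CCCCCCCC(=O)O | starting material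
16 | 4-[(1S,2R)-3,3-dimethyl-2-(3-oxobutyl)cyclobutyl]pent-4-en-1-yl (9Z,12Z)-octadeca-9,12-dienoate (IN0146) | C=C(CCCOC(=O)CCCCCCC/C=C\C/C=C\CCCCC)[C@H]1CC(C)(C)[C@@H]1CCC(C)=O | target

**Totals.** Total step count: 8. Longest linear sequence: 8 steps (1 → 16); the Grignard reagent is made and used within step 5.

**Steps most likely to fail**

Step 4 (proposed new method). The β-alkyl chelate may absorb too weakly or relax without reaching a reactive triplet. Hydrogen transfer from the γ-CH2 of the (Z)-isomer may deconjugate the acceptor. First bond formation at the β-carbon may leak material into the head-to-head adduct. Facial discrimination may be insufficient without a β-aryl group. The fallback uses known chemistry and takes the ring from the chiral pool. It does not set out from a numbered compound of the route but from commercial (−)-β-caryophyllene F1, whose trans-fused cyclobutane already has the (1S,2R) arrangement with CMe2 next to C-2. Ozonolysis with one equivalent of O3 in CH2Cl2 at −78 °C and Me2S work-up should cleave only the strained endocyclic trisubstituted alkene and give keto aldehyde F2. NaBH4 (0.3 equiv) in CH2Cl2/EtOH at −78 °C should then reduce the aldehyde in preference to the methyl ketone. The fallback comes back to the route at keto alcohol 14, which goes on through step 8.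

Step 5. The Grignard reagent may act as a base at C-1 (loss of pyrazolide through a ketene, or epimerisation), or adduct 11 may collapse early and take up a second equivalent. The fallback sets out from 8. Treatment with MeNH(OMe)·HCl and iPrMgCl in THF at −20 °C should exchange the pyrazole for the amine and give Weinreb amide F3. Grignard reagent 10 in THF at 0 °C then adds once, and the fallback comes back to the route at ketone 12.

Step 6. The basic ylide may enolise the ketone, so that conversion stalls and C-1 equilibrates. The fallback sets out from 12 and replaces the Wittig reaction by a Peterson olefination. The weakly basic organocerium reagent from Me3SiCH2MgCl and anhydrous CeCl3 in THF (−78 → 0 °C) should add to the carbonyl group and give β-hydroxysilane F4. KH in THF (0 °C → rt) then effects syn-elimination, and the fallback comes back to the route at alkene 13.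

**Further compounds**

F1 | step 4 | (−)-β-caryophyllene, (1R,4E,9S)-4,11,11-trimethyl-8-methylidenebicyclo[7.2.0]undec-4-ene (commercial) | C/C/1=C\CCC(=C)[C@H]2CC([C@@H]2CC1)(C)C
F2 | step 4 | 4-[(1S,2R)-3,3-dimethyl-2-(3-oxobutyl)cyclobutyl]pent-4-enal | C=C(CCC=O)[C@H]1CC(C)(C)[C@@H]1CCC(C)=O
F3 | step 5 | (1S,2R)-N-methoxy-N,3,3-trimethyl-2-[2-(2-methyl-1,3-dioxolan-2-yl)ethyl]cyclobutane-1-carboxamide | CON(C)C(=O)[C@H]1CC(C)(C)[C@@H]1CCC2(C)OCCO2
F4 | step 6 | 5-[(tert-butyldimethylsilyl)oxy]-2-{(1S,2R)-3,3-dimethyl-2-[2-(2-methyl-1,3-dioxolan-2-yl)ethyl]cyclobutyl}-1-(trimethylsilyl)pentan-2-ol (either configuration at the carbinol carbon) | CC(C)(C)[Si](C)(C)OCCCC(O)(C[Si](C)(C)C)[C@H]1CC(C)(C)[C@@H]1CCC2(C)OCCO2
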